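The route rests on cutting C3–C4 of the heptanoid chain (C1 on the para-bridged ring B, C7 on the meta-bridged ring A). The feature exploited is the C5 ketone with C4 and C3 on its ring B side and C1 benzylic to electron-rich ring B: the ketone defines a C4 enolate, and C1–C3 an aryl-stabilised allyl cation. Both are stored in the 15-membered 1-arylallyl beta-keto lactone 10, closed by easy C–O bond formation through an acylketene. Zerovalent palladium then expels CO2 and replaces the O–C(=O) link by C2–C3, which forms the C3–C4 bond and the 15-membered cyclophane ketone 13 in one operation.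

Key step: step 8

Remark: the macrocycles 10, 13 and 14 each count 15 ring atoms (seven bridge atoms, four of ring B, the ether oxygen, three of ring A), so they are carbocycles apart from that oxygen; C1 is a stereocentre only in 7 to 10, is carried racemic and is erased in step 8 (the target is achiral); 7, 8 and 10 hold an acid-labile 1-arylallyl C–O bond and should be purified on Et3N-deactivated silica.

Step 1
Reactants: 1 methyl 3-(4-methoxyphenyl)propanoate
Product: 2 methyl 3-(3-iodo-4-methoxyphenyl)propanoate
Conditions: NIS (1.05 equiv), CF3CO2H (0.3 equiv), MeCN, rt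
Reagents that add atoms: N-iodosuccinimide, O=C1CCC(=O)N1I
Why: Electrophilic aromatic iodination should go ortho to the methoxy group, the strongest donor, because its para position is blocked by the propanoate chain, and the iodide rather than the bromide is chosen to ease the hindered coupling of step 2.

Step 2
Reactants: 2 methyl 3-(3-iodo-4-methoxyphenyl)propanoate; 3 2-methoxyresorcinol (3 equiv)
Product: 4 methyl 3-[3-(3-hydroxy-2-methoxyphenoxy)-4-methoxyphenyl]propanoate
Conditions: CuI (10 mol %), picolinic acid (20 mol %), K3PO4 (4 equiv), DMSO, 85 °C
Reagents that add atoms: none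
Why: Ullmann-type diaryl ether coupling under picolinic acid ligation tolerates ortho substituents on both partners and a methyl ester, the two hydroxy groups of 3 are equivalent by symmetry so no regiochemical question arises, and the excess of water-soluble 3 should hold back a second arylation.

Step 3
Reactants: 4 methyl 3-[3-(3-hydroxy-2-methoxyphenoxy)-4-methoxyphenyl]propanoate
Product: 5 methyl 3-[3-(4-formyl-3-hydroxy-2-methoxyphenoxy)-4-methoxyphenyl]propanoate
Conditions: MgCl2 (2 equiv), Et3N (4 equiv), (CH2O)n (6 equiv), MeCN, reflux; then 1 M HCl
Reagents that add atoms: paraformaldehyde (reacts as formaldehyde), C=O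
Why: Magnesium-mediated ortho-formylation of phenols (Casnati–Skattebøl reaction) delivers formaldehyde within the magnesium phenoxide only to a free ortho carbon, and since the other ortho carbon of ring B carries OMe the aldehyde (future C1) can enter only para to the aryloxy group, which sets the para bridge of ring B without a blocking group.

Step 4
Reactants: 5 methyl 3-[3-(4-formyl-3-hydroxy-2-methoxyphenoxy)-4-methoxyphenyl]propanoate
Product: 6 methyl 3-{3-[3-(benzyloxy)-4-formyl-2-methoxyphenoxy]-4-methoxyphenyl}propanoate
Conditions: BnBr (1.2 equiv), K2CO3 (2 equiv), DMF, 50 °C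
Reagents that add atoms: benzyl bromide, BrCc1ccccc1
Why: Williamson etherification of a chelated salicylaldehyde-type phenol is routine in warm DMF, and benzyl is chosen because it blocks ortho-quinone methide formation from the later carbinol and falls off in the final hydrogenation at no cost in steps.

Step 5
Reactants: 6 methyl 3-{3-[3-(benzyloxy)-4-formyl-2-methoxyphenoxy]-4-methoxyphenyl}propanoate
Product: 7 methyl 3-{3-[3-(benzyloxy)-4-(1-hydroxyprop-2-en-1-yl)-2-methoxyphenoxy]-4-methoxyphenyl}propanoate (racemic at C1)
Conditions: CH2=CHMgBr (1.15 equiv), THF, −78 °C; aq NH4Cl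
Reagents that add atoms: vinylmagnesium bromide, C=C[Mg]Br
Why: Grignard 1,2-addition is much faster at an aryl aldehyde than at a methyl ester at low temperature, and the new C1 stereocentre is formed racemic on purpose since it is erased in step 8.

Step 6
Reactants: 7 methyl 3-{3-[3-(benzyloxy)-4-(1-hydroxyprop-2-en-1-yl)-2-methoxyphenoxy]-4-methoxyphenyl}propanoate
Product: 8 tert-butyl 5-{3-[3-(benzyloxy)-4-(1-hydroxyprop-2-en-1-yl)-2-methoxyphenoxy]-4-methoxyphenyl}-3-oxopentanoate (racemic at C1)
Conditions: tBuOAc (4.2 equiv), LiN(iPr)2 (4.0 equiv), THF, −78 °C; then 7, −78 to −20 °C; aq NH4Cl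
Reagents that add atoms: tert-butyl acetate, CC(=O)OC(C)(C)C
Why: Crossed Claisen condensation of a methyl ester with excess lithium tert-butyl acetate enolate is well established on unprotected hydroxy esters, one equivalent being spent on the alkoxide and one on the product enolate (which shields the new ketone), so C4 and the future lactone carbonyl are installed without any protecting group.

Step 7
Reactants: 8 tert-butyl 5-{3-[3-(benzyloxy)-4-(1-hydroxyprop-2-en-1-yl)-2-methoxyphenoxy]-4-methoxyphenyl}-3-oxopentanoate
Product: 10 macrocyclic (15-membered) 1-arylallyl beta-keto lactone (ring B benzyl ether; racemic at C1), via acylketene 9 (not isolated)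
Conditions: toluene, reflux, syringe-pump addition of 8 over 12 h, final 1 mM, slow distillation of toluene/tBuOH
Reagents that add atoms: none
Why: tert-Butyl beta-keto esters lose tert-butanol at about 110 °C to give acylketenes, and capture of acylketene 9 by the tethered secondary carbinol at high dilution is the known acylketene macrolactonisation, a neutral C–O ring closure that spares the acid-labile 1-arylallyl unit and is driven by distilling off tert-butanol.

Step 8
Reactants: 10 macrocyclic (15-membered) 1-arylallyl beta-keto lactone
Product: 13 (E)-1,2-dehydrojuglanin A benzyl ether, via pi-allylpalladium beta-keto carboxylate 11 (not isolated), via pi-allylpalladium C4 enolate 12 (not isolated)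
Conditions: Pd2(dba)3 (5 mol %), PPh3 (25 mol %), degassed toluene, 50 °C, syringe-pump addition of 10 over 10 h, final 1 mM
Reagents that add atoms: none
Why: Proposed new method: zerovalent palladium should ionise the benzylic and allylic C1–O bond of 10 to the syn 1-aryl pi-allyl complex of divalent palladium 11, its tethered beta-keto carboxylate should lose CO2 to unveil the C4 enolate 12, and C-alkylation at C3 should release 13 and return the catalyst. The closest known reaction type is the Carroll-type decarboxylative allylation of open-chain allyl beta-keto esters in the Tsuji–Trost manifold, backed by palladium-catalysed macrocyclisation through intramolecular allylic alkylation; new here is that leaving group and nucleophile are two halves of one macrolactone. The 15-membered ring closes by intramolecular attack of enolate carbon C4 on the distal allyl terminus C3, so that C2 and C3 move from the exocyclic vinyl group into the ring and take the place of the departing O–C(=O) unit, the ring size staying at 15. No stereocentre is formed, racemic C1 becomes trigonal, and the E alkene follows from the syn geometry of the aryl-substituted allyl complex, any Z isomer converging in step 9. Enolate regiochemistry is secured because the charge appears only at the carbon that loses CO2 (if C-allylation of the carboxylate-bearing carbon came first, the same C3–C4 bond would result), and terminus selectivity is secured by the aryl group on C1, which hinders that end, rewards attack at C3 by styrene conjugation and leaves the branched 13-membered ring at a disadvantage. The allyl unit has no hydrogen for diene-forming elimination, and ring closure is favoured over oligomerisation by the non-polar solvent, which keeps the ion pair tight, and by slow addition at high dilution.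

Step 9
Reactants: 13 (E)-1,2-dehydrojuglanin A benzyl ether
Product: 14 juglanin A
Conditions: H2 (1 atm), Pd/C (10 wt %), EtOAc–MeOH, rt
Reagents that add atoms: none
Why: Heterogeneous catalytic hydrogenation should saturate the C1–C2 styrene and hydrogenolyse the benzyl ether in the same flask, while the dialkyl ketone, the diaryl ether and the methyl ethers are inert under one atmosphere of hydrogen.

Compound list
1 | methyl 3-(4-methoxyphenyl)propanoate | COC(=O)CCc1ccc(OC)cc1 | starting material
2 | methyl 3-(3-iodo-4-methoxyphenyl)propanoate | COC(=O)CCc1ccc(OC)c(I)c1 | intermediate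
3 | 2-methoxyresorcinol (2-methoxybenzene-1,3-diol) | COc1c(O)cccc1O | starting material
4 | methyl 3-[3-(3-hydroxy-2-methoxyphenoxy)-4-methoxyphenyl]propanoate | COC(=O)CCc1ccc(OC)c(Oc2cccc(O)c2OC)c1 | intermediate
5 | methyl 3-[3-(4-formyl-3-hydroxy-2-methoxyphenoxy)-4-methoxyphenyl]propanoate | COC(=O)CCc1ccc(OC)c(Oc2ccc(C=O)c(O)c2OC)c1 | intermediate
6 | methyl 3-{3-[3-(benzyloxy)-4-formyl-2-methoxyphenoxy]-4-methoxyphenyl}propanoate | COC(=O)CCc1ccc(OC)c(Oc2ccc(C=O)c(OCc3ccccc3)c2OC)c1 | intermediate
7 | methyl 3-{3-[3-(benzyloxy)-4-(1-hydroxyprop-2-en-1-yl)-2-methoxyphenoxy]-4-methoxyphenyl}propanoate, racemic | COC(=O)CCc1ccc(OC)c(Oc2ccc(C(O)C=C)c(OCc3ccccc3)c2OC)c1 | intermediate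
8 | tert-butyl 5-{3-[3-(benzyloxy)-4-(1-hydroxyprop-2-en-1-yl)-2-methoxyphenoxy]-4-methoxyphenyl}-3-oxopentanoate, racemic | CC(C)(C)OC(=O)CC(=O)CCc1ccc(OC)c(Oc2ccc(C(O)C=C)c(OCc3ccccc3)c2OC)c1 | intermediate
9 | acylketene O=C=CH–C(=O)–CH2CH2–(ring A) with the free vinyl carbinol on ring B, racemic, not isolated | O=C=CC(=O)CCc1ccc(OC)c(Oc2ccc(C(O)C=C)c(OCc3ccccc3)c2OC)c1 | intermediate
10 | 15-membered beta-keto lactone, ester oxygen on benzylic C1, vinyl group C2=C3 on C1, ring B benzyl ether, racemic at C1 | COc1ccc2cc1Oc1ccc(c(OCc3ccccc3)c1OC)C(C=C)OC(=O)CC(=O)CC2 | intermediate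
11 | ring-opened 1-aryl pi-allyl complex of divalent palladium with tethered beta-keto carboxylate (PPh3 ligands omitted, allyl drawn in its sigma form bound at C3), not isolated | COc1ccc(CCC(=O)CC(=O)[O-])cc1Oc1ccc(/C=C/C[Pd+])c(OCc2ccccc2)c1OC | intermediate
12 | the same pi-allyl complex after loss of CO2, carrying the C4 enolate of the methyl ketone (PPh3 ligands omitted, sigma form), not isolated | COc1ccc(CCC(=C)[O-])cc1Oc1ccc(/C=C/C[Pd+])c(OCc2ccccc2)c1OC | intermediate
13 | (E)-1,2-dehydrojuglanin A benzyl ether (15-membered cyclophane ketone, E alkene C1=C2) | COc1ccc2cc1Oc1ccc(c(OCc3ccccc3)c1OC)/C=C/CCC(=O)CC2 | intermediate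
14 | juglanin A (achiral) | COc1ccc2cc1Oc1ccc(c(O)c1OC)CCCCC(=O)CC2 | target

Total step count: 9. Longest linear sequence: 9 steps (1 to 14; 3 enters at step 2).

Steps most likely to fail

Step 8 (key step). After ionisation the enolate may be protonated, or it may be captured by the allyl complex of a second molecule, so that chain growth outruns ring closure. The fallback uses known chemistry, palladium-catalysed macrocyclisation by intramolecular allylic alkylation with a stabilised nucleophile, and sets out from 8. ClCO2Me and pyridine in CH2Cl2 at 0 °C should convert the carbinol into the allylic methyl carbonate F1. Pd2(dba)3 and PPh3 in THF at reflux under slow addition should ionise the carbonate. The methoxide formed on CO2 loss deprotonates the beta-keto ester, and the long-lived stabilised carbanion should close the same C3–C4 bond to the macrocyclic tert-butyl beta-keto ester F2 (racemic at C4). Hydrogenation over Pd/C should give the saturated phenol F3. Catalytic TsOH in toluene at 80 °C should then remove the tert-butyl group and CO2, and the sequence rejoins the route at 14.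

Step 7. The acylketene may be intercepted by a second molecule, tert-butanol may add back faster than the strained ring closes, or the carbinol may suffer allylic transposition during long heating. The fallback replaces heat by thiophilic-metal activation of a thioester at room temperature and sets out from 7. LiOH in THF–water, followed by careful acidification to pH 5, should give the hydroxy acid F4. 1,1'-Carbonyldiimidazole (1.0 equiv, THF) should give the acyl imidazolide F5. This is treated in the same flask with Mg(O2CCH2COStBu)2 (magnesium malonate C-acylation with loss of CO2) to give the S-tert-butyl beta-keto thioester F6. AgOCOCF3 with Na2HPO4 buffer in dilute toluene–THF at rt should abstract the thiolate and let the carbinol close the lactone, rejoining the route at 10.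

Step 2. Coupling at a C–O bond flanked by ortho substituents on both rings may be slow, which leaves room for protodeiodination, a second arylation or ester hydrolysis at 85 °C. The fallback switches to an oxidative Chan–Lam coupling and sets out from 2. Miyaura borylation (PdCl2(dppf), B2pin2, KOAc, dioxane, 80 °C) should give the aryl pinacol boronate F7. This is coupled with excess 3 using Cu(OAc)2, B(OH)3, pyridine and 4 Å sieves in MeCN under air, rejoining the route at 4.

Further compounds
F1 | step 8 | tert-butyl 5-{3-[3-(benzyloxy)-2-methoxy-4-(1-(methoxycarbonyloxy)prop-2-en-1-yl)phenoxy]-4-methoxyphenyl}-3-oxopentanoate, racemic | CC(C)(C)OC(=O)CC(=O)CCc1ccc(OC)c(Oc2ccc(C(C=C)OC(=O)OC)c(OCc3ccccc3)c2OC)c1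
F2 | step 8 | (E)-1,2-dehydrojuglanin A benzyl ether carrying CO2tBu on C4, racemic at C4 | COc1ccc2cc1Oc1ccc(c(OCc3ccccc3)c1OC)/C=C/CC(C(=O)OC(C)(C)C)C(=O)CC2
F3 | step 8 | juglanin A carrying CO2tBu on C4, racemic at C4 | COc1ccc2cc1Oc1ccc(c(O)c1OC)CCCC(C(=O)OC(C)(C)C)C(=O)CC2
F4 | step 7 | 3-{3-[3-(benzyloxy)-4-(1-hydroxyprop-2-en-1-yl)-2-methoxyphenoxy]-4-methoxyphenyl}propanoic acid, racemic | OC(=O)CCc1ccc(OC)c(Oc2ccc(C(O)C=C)c(OCc3ccccc3)c2OC)c1
F5 | step 7 | acyl imidazolide of F4, racemic | O=C(CCc1ccc(OC)c(Oc2ccc(C(O)C=C)c(OCc3ccccc3)c2OC)c1)n1ccnc1
F6 | step 7 | S-tert-butyl 5-{3-[3-(benzyloxy)-4-(1-hydroxyprop-2-en-1-yl)-2-methoxyphenoxy]-4-methoxyphenyl}-3-oxopentanethioate, racemic | CC(C)(C)SC(=O)CC(=O)CCc1ccc(OC)c(Oc2ccc(C(O)C=C)c(OCc3ccccc3)c2OC)c1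
F7 | step 2 | methyl 3-[4-methoxy-3-(4,4,5,5-tetramethyl-1,3,2-dioxaborolan-2-yl)phenyl]propanoate | COC(=O)CCc1ccc(OC)c(B2OC(C)(C)C(C)(C)O2)c1
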